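## Structural features

The target is the linear tetramer epicatechin-(4β→6)-epicatechin-(4β→8)-epicatechin-(4β→6)-epicatechin, built from four (2R,3R)-2-arylchroman-3-ol units (ring A, ring C and the catechol ring B in each), numbered 1 to 4 from the top. Three benzylic C–C bonds join them: C4 of unit 1 to C6 of unit 2, C4 of unit 2 to C8 of unit 3, and C4 of unit 3 to C6 of unit 4. There are eleven stereocentres; C2 and C3 are cis in every unit, and units 1 to 3 carry in addition a C4 centre whose aryl group is trans to the neighbouring 3-hydroxyl, so that these units hold contiguous C2–C3–C4 triads. The twenty free hydroxyls make the compound sensitive to air and base, C2 epimerises in base, and each interflavan bond is a bond to a phloroglucinol-type ring that acid can cleave. The real difficulty lies in the two 4→6 bonds, because intermolecular arylation of a 5,7-dioxygenated ring A goes to C8, and in holding the chain at exactly four units. Units 1–2 and units 3–4 are the same 4β→6 dimer, so the tetramer is one dimer used twice and joined through the only 4→8 bond. In the lower unit of that dimer ring C is fused to ring A through O1–C8a and C4–C4a with C6 para to C8a, and the key step exploits this: a phenol that already carries the upper unit para to its hydroxyl and a formyl group ortho to it can be annulated to ring C only in the 4→6 sense.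

## Logic of the disconnections

**20 ⇒ 19.** Eighteen O–benzyl bonds and three C8–Br bonds are put back. The free polyphenol is too fragile to carry through any step, so everything before the last step runs on a lipophilic, non-oxidisable compound. The demand is a single neutral hydrogenolysis that cleaves all C–O(benzyl) and C–Br bonds but leaves the benzylic interflavan C–C bonds and the C2–O1 bonds alone.

**19 ⇒ 18 + 16.** The bond cut is C4 of unit 2 to C8 of unit 3. It is the only 4→8 bond, the natural site of ring A arylation, and it divides the tetramer into two halves of the same skeleton, so that 18 can be made from 16. The demand is that the C4 cation from 18 is taken only by C8 of the upper unit of 16 and from the face trans to the 3-hydroxyl. Every other C8 position therefore carries bromine, which blocks or deactivates the rings that must not react.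

**18 ⇒ 17 ⇒ 16.** The C4–O ether bond of the lower unit and the C8–Br bond of the upper unit are removed. These two functionalisations turn the nucleophilic dimer into the electrophilic one. The demands are hydride abstraction at the C4 methylene of the lower unit and not at the interflavan methine, and bromination at C8 of the one ring A that still has free positions.

**16 ⇒ 15 ⇒ 14 ⇒ 13.** The C3–H bond and then the C3–O bond are traced back to a C3–CHO bond. The formyl carbon is what makes the ring closure of the key step possible and is excised afterwards. The demands are oxygen insertion on the alkenyl side of the aldehyde, a ketone that does not enolise towards C2, and hydride delivery that gives the 2,3-cis alcohol.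

**13 ⇒ 10 + 12.** The bonds cut are O1–C2 and C3–C4 of ring C of the lower unit. This reduces the dimer to an arylated salicylaldehyde and a three-carbon enal, and the 4→6 connectivity is decided by where the substituents of 10 already sit. The demand is enantioface selection at C2 by the catalyst, and addition of a phenol that is hydrogen-bonded to its own formyl group.

**12 ⇒ 11.** The Cα=Cβ bond is cut. A stabilised ylide gives the E-alkene needed for a defined iminium geometry.

**10 ⇒ 9 ⇒ 8.** The C–CHO and C–Br bonds ortho to the phenol are removed. In 8 both ortho carbons are equivalent, so which group goes where is not a regiochemical question. The demands are that bromination stops after one substitution and picks the phenol ring over the ether rings, and that formylation then takes the only ortho carbon left.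

**8 ⇒ 7 ⇒ 6 ⇒ 5.** Two O–benzyl bonds and one O–Si bond are removed. The hydroxyl para to the flavanyl group must become O1 of the lower unit and the two ortho hydroxyls must become O5 and O7. The demand is a silylation that picks the unhindered para hydroxyl; a wrong silylation can be undone with fluoride and repeated.

**5 ⇒ 3 + 4.** The C4–aryl bond is cut. 4 is threefold symmetric, so no positional isomer can form, and as a free triphenol it is a better nucleophile than ring A of 3 or of 5, which keeps oligomerisation of the flavan down. A ring that already carried bromine would be deactivated in the way this plan uses for its caps, so bromine is brought in only after this bond exists. The demand is β-attack, which the 2,3-cis substituents enforce, and an excess of 4 against double arylation.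

**3 ⇒ 2 ⇒ 1.** The C4–O bond and five O–benzyl bonds are removed. 1 supplies C2 and C3 of units 1 and 3 from the chiral pool. The demand is perbenzylation without epimerisation at C2 and oxidation at C4 only.

## Other disconnections considered

Alternative 1: The cut is C4–C4a of ring C of unit 1, closed onto a chain that is already bonded to C6 of unit 2.
- Forward key step: the epoxy aryl ether A2 is treated with BF3·OEt2, and the arene carbon ortho to the ether oxygen opens the benzylic epoxide carbon in a 6-endo Friedel–Crafts closure to give A1.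
- In its favour: the 3-hydroxyl appears directly at the right oxidation level and trans to the new C4–C4a bond. No formyl excision and no ketone reduction are needed, and on this point of redox economy after ring closure it is better than the chosen plan.
- Equal to the chosen plan: the 4→6 connectivity is fixed by construction, and A1 is the same kind of dimer as 16 and could serve as both halves.
- Against it here: A2 carries three stereocentres in an open chain (the carbinol carbon that becomes C2 and both epoxide carbons). They must be set by reagent control and survive aryl ether formation at an ionisable benzylic carbinol.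
- Against it here: the carbon chain must first be attached to C6 of an 8-bromoflavan, its least reactive position, so the difficult 4→6 bond is moved and not avoided.
- Mechanism: a Lewis acid acts next to an electron-rich flavan and an ionising benzylic centre, with 5-exo closure and loss of C4 configuration as possible leaks. The chosen step runs under near-neutral amine catalysis.
- Step economy: shorter after the ring closure, longer before it, and judged longer overall.

Alternative 2: The cut is ring A of unit 4 itself, at C4a–C8a, C5–C6 and C8–C8a.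
- Forward key step: the cyclobutenone A4 and the siloxyalkyne A5 are heated in toluene. Electrocyclic opening of A4 gives a vinylketene, and its [2+2] addition to the ynol ether forms C4a–C8a and C5–C6. A second ring opening and a 6π closure then form C8–C8a, and tautomerisation gives the phenol A3.
- Structure: the flavanyl group sits on C2 of A4, the alkene carbon next to the carbonyl. That carbon ends up between the silyloxy and benzyloxy carbons of the new ring, which is C6 of unit 4; the methylene of A4 becomes C8 and the carbonyl carbon becomes C8a.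
- In its favour: ring A emerges with each oxygen differently protected (free at C8a, silyl at O5, benzyl at O7). On this point it is better than the chosen plan, which spends steps 4 to 6 on the same differentiation.
- In its favour: no Lewis acid is present, and the position of unit 3 is as secure as in the chosen plan.
- Against it here: A3 has neither ring C nor a new stereocentre. The cinnamyl chain must still be turned into C2 and C3, O5 re-protected and C8 blocked.
- Against it here: A4 needs a four-membered 1,3-dicarbonyl unit attached through its central carbon to C4 of the flavan and then O-benzylated, which has no close model on flavans, and A5 is a labile ynol ether with an allylic chain.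
- Mechanism: a pericyclic cascade that creates no stereocentre, whereas the chosen step creates C2.
- Step economy: clearly more steps after the key step than in the chosen plan.

Key step: step 10

Assumption: the sense of induction in step 10 is taken from the usual shielding model for (E)-iminium ions of diarylprolinol silyl ethers; if this substrate shows the opposite sense, the enantiomeric catalyst is the one to use.

Remark on the design: ring A of the lower unit is taken from phloroglucinol (4) and the bromine is introduced only after the arylation, at the free-phenol stage. A brominated, silylated ring would be a deactivated and hindered nucleophile that cannot outrun arylation of ring A of the product.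

Naming: "penta-O-benzylepicatechin-4β-yl" is the (2R,3R)-3,5,7-tris(benzyloxy)-2-[3,4-bis(benzyloxy)phenyl]chroman-4-yl group, bonded through C4 on the face trans to the 3-benzyloxy group; "8-bromo-penta-O-benzylepicatechin-4β-yl" is the same group with bromine at C8.

Step 1
Reactants: 1 (−)-epicatechin
Product: 2 penta-O-benzylepicatechin [(2R,3R)-3,5,7-tris(benzyloxy)-2-[3,4-bis(benzyloxy)phenyl]chromane]
Conditions: BnBr (6 equiv), NaH (6 equiv), DMF, −20 °C to rt
Reagents that add atoms: benzyl bromide, BrCc1ccccc1
Why: Williamson etherification of the four phenols and, with the excess of NaH, of the secondary alcohol; benzyl bromide is present from the start and the temperature is kept low so that the phenoxides are trapped before base-induced epimerisation at C2 can begin.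

Step 2
Reactants: 2 penta-O-benzylepicatechin
Product: 3 (2R,3R,4S)-3,5,7-tris(benzyloxy)-2-[3,4-bis(benzyloxy)phenyl]-4-(2-ethoxyethoxy)chromane
Conditions: DDQ (1.5 equiv), 2-ethoxyethanol (5 equiv), CH2Cl2, rt
Reagents that add atoms: 2-ethoxyethanol, CCOCCO
Why: Oxidative benzylic etherification: DDQ abstracts hydride from C4, the position stabilised by the three oxygens of ring A, and the alcohol adds to the cation trans to the 3-benzyloxy group. The configuration at C4 is of no consequence because the centre is ionised again in step 3.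

Step 3
Reactants: 3 (2R,3R,4S)-3,5,7-tris(benzyloxy)-2-[3,4-bis(benzyloxy)phenyl]-4-(2-ethoxyethoxy)chromane; 4 phloroglucinol
Product: 5 2-(penta-O-benzylepicatechin-4β-yl)benzene-1,3,5-triol
Conditions: phloroglucinol in fivefold excess, BF3·OEt2 (0.5 equiv), THF–CH2Cl2, −20 to 0 °C
Reagents that add atoms: none
Why: Friedel–Crafts arylation by the C4 cation of a 4-alkoxyflavan, the laboratory form of the classical trapping of flavan-4-yl cations by phloroglucinol; all three ring carbons of 4 are equivalent and its excess keeps double arylation and attack on ring A of the flavan low. The new C4 centre is set by the substrate: the 2-aryl and 3-benzyloxy groups both lie on the α face, so the arene should enter on the β face (3,4-trans).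

Step 4
Reactants: 5 2-(penta-O-benzylepicatechin-4β-yl)benzene-1,3,5-triol
Product: 6 2-(penta-O-benzylepicatechin-4β-yl)-5-(triisopropylsilyloxy)benzene-1,3-diol
Conditions: TIPSCl (1.05 equiv), imidazole (2.2 equiv), DMF, 0 °C
Reagents that add atoms: triisopropylsilyl chloride, CC(C)[Si](Cl)(C(C)C)C(C)C
Why: Sterically controlled silylation: the hydroxyl para to the flavanyl group has two hydrogen neighbours, while each of the other two is flanked by the bulky flavanyl substituent, so the large silyl chloride should take the para oxygen. Mis-silylated material can be returned to 5 with fluoride.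

Step 5
Reactants: 6 2-(penta-O-benzylepicatechin-4β-yl)-5-(triisopropylsilyloxy)benzene-1,3-diol
Product: 7 [3,5-bis(benzyloxy)-4-(penta-O-benzylepicatechin-4β-yl)phenoxy]triisopropylsilane
Conditions: BnBr (3 equiv), K2CO3 (4 equiv), dry DMF, rt
Reagents that add atoms: benzyl bromide, BrCc1ccccc1
Why: Williamson etherification of the two remaining phenols; phenoxide O-alkylation is little affected by ortho substituents, a dipolar aprotic solvent favours O- over C-benzylation, and an aryl triisopropylsilyl ether is stable to anhydrous carbonate at room temperature.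

Step 6
Reactants: 7 [3,5-bis(benzyloxy)-4-(penta-O-benzylepicatechin-4β-yl)phenoxy]triisopropylsilane
Product: 8 3,5-bis(benzyloxy)-4-(penta-O-benzylepicatechin-4β-yl)phenol
Conditions: TBAF (1.1 equiv), AcOH (1.1 equiv), THF, 0 °C
Reagents that add atoms: none
Why: Fluoride cleavage of the aryl silyl ether; acetic acid protonates the electron-rich phenoxide as it forms, so that it is not exposed to air as the anion.

Step 7
Reactants: 8 3,5-bis(benzyloxy)-4-(penta-O-benzylepicatechin-4β-yl)phenol
Product: 9 2-bromo-3,5-bis(benzyloxy)-4-(penta-O-benzylepicatechin-4β-yl)phenol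
Conditions: NBS (1.0 equiv), CH2Cl2, −78 to −40 °C
Reagents that add atoms: N-bromosuccinimide, BrN1C(=O)CCC1=O
Why: Electrophilic ortho-bromination of a phenol, which should be far faster than substitution of the aryl ether rings; the two ortho carbons are equivalent, the para carbon is occupied, and the first bromine slows a second substitution, so one equivalent at low temperature should stop at 9.

Step 8
Reactants: 9 2-bromo-3,5-bis(benzyloxy)-4-(penta-O-benzylepicatechin-4β-yl)phenol
Product: 10 3-bromo-2-hydroxy-4,6-bis(benzyloxy)-5-(penta-O-benzylepicatechin-4β-yl)benzaldehyde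
Conditions: MgCl2 (3 equiv), Et3N (6 equiv), (CH2O)n (10 equiv), THF, 65 °C
Reagents that add atoms: paraformaldehyde (as formaldehyde), C=O
Why: Casnati–Skattebøl ortho-formylation: the magnesium phenoxide delivers formaldehyde to the ortho carbon and a second formaldehyde takes up hydride from the hydroxymethyl stage. Only one ortho carbon is free and the aryl ethers do not react, as in the known conversion of 2-bromophenols into 3-bromosalicylaldehydes.

Step 9
Reactants: 11 3,4-bis(benzyloxy)benzaldehyde
Product: 12 (E)-3-[3,4-bis(benzyloxy)phenyl]prop-2-enal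
Conditions: Ph3P=CHCHO (1.1 equiv), toluene, 80 °C
Reagents that add atoms: (triphenylphosphoranylidene)acetaldehyde, O=CC=P(c1ccccc1)(c1ccccc1)c1ccccc1
Why: Wittig two-carbon homologation with a stabilised ylide, which should give the E-enal; a small excess of ylide limits a second homologation of the product.

Step 10
Reactants: 10 3-bromo-2-hydroxy-4,6-bis(benzyloxy)-5-(penta-O-benzylepicatechin-4β-yl)benzaldehyde; 12 (E)-3-[3,4-bis(benzyloxy)phenyl]prop-2-enal
Product: 13 (2R)-5,7-bis(benzyloxy)-2-[3,4-bis(benzyloxy)phenyl]-8-bromo-6-(penta-O-benzylepicatechin-4β-yl)-2H-chromene-3-carbaldehyde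
Conditions: enal in 1.5-fold excess, (S)-2-[diphenyl(trimethylsilyloxy)methyl]pyrrolidine (20 mol %), 2-nitrobenzoic acid (20 mol %), toluene, rt
Reagents that add atoms: none
Why: The secondary amine condenses with 12 to an (E)-iminium ion, and the phenol of 10, acidified by the ortho bromine and the ortho formyl group, adds to its β-carbon to form O1–C2. The enamine so formed attacks the neighbouring aryl aldehyde to form C3–C4 in a 6-exo-trig aldol closure of ring C, and loss of water followed by hydrolysis releases 13 and the amine. The closest known reaction is the diarylprolinol-silyl-ether-catalysed oxa-Michael–aldol condensation of salicylaldehydes with cinnamaldehydes to 2-aryl-2H-chromene-3-carbaldehydes. C2 is the only new stereocentre and is set by the catalyst, whose diphenyl(trimethylsilyloxy)methyl group covers the Re face of the β-carbon so that the phenol should enter on the Si face and give 2R, the remote stereocentres of the upper unit playing no part. Because the conjugate addition is reversible, the selectivity rests on faster aldol closure of the favoured adduct, and the two C2 epimers are in any case diastereomers that can be separated. Regiochemistry needs no control, since the formyl group fixes C4a and the single free phenol fixes O1, every other oxygen being benzylated. The weak acid speeds iminium formation and the final dehydration.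

Step 11
Reactants: 13 (2R)-5,7-bis(benzyloxy)-2-[3,4-bis(benzyloxy)phenyl]-8-bromo-6-(penta-O-benzylepicatechin-4β-yl)-2H-chromene-3-carbaldehyde
Product: 15 (2R)-5,7-bis(benzyloxy)-2-[3,4-bis(benzyloxy)phenyl]-8-bromo-6-(penta-O-benzylepicatechin-4β-yl)chroman-3-one, via enol formate 14 (not isolated)
Conditions: m-CPBA (1.2 equiv), CH2Cl2, 0 °C; then KHCO3, MeOH, 0 °C
Reagents that add atoms: 3-chloroperbenzoic acid, OOC(=O)c1cccc(Cl)c1
Why: Baeyer–Villiger oxidation of an α,β-unsaturated aldehyde: the electron-rich alkenyl group migrates in preference to hydrogen and gives the enol formate, whose very labile ester is cleaved by methanol. The freed enol ketonises by protonation at C4, so C2 is not involved; mild bicarbonate at 0 °C and use of the crude ketone guard against enolisation towards C2.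

Step 12
Reactants: 15 (2R)-5,7-bis(benzyloxy)-2-[3,4-bis(benzyloxy)phenyl]-8-bromo-6-(penta-O-benzylepicatechin-4β-yl)chroman-3-one
Product: 16 (2R,3R)-5,7-bis(benzyloxy)-2-[3,4-bis(benzyloxy)phenyl]-8-bromo-6-(penta-O-benzylepicatechin-4β-yl)chroman-3-ol
Conditions: LiBH(s-Bu)3 (1.5 equiv), THF, −78 °C; then H2O
Reagents that add atoms: none
Why: Reduction of a flavan-3-one with a bulky hydride, the known way from 2,3-trans to 2,3-cis flavan-3-ols: the reagent approaches along the equatorial direction, away from the equatorial 2-aryl group, and gives the axial alcohol cis to that group (3R). The aryl bromide is inert at −78 °C.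

Step 13
Reactants: 16 (2R,3R)-5,7-bis(benzyloxy)-2-[3,4-bis(benzyloxy)phenyl]-8-bromo-6-(penta-O-benzylepicatechin-4β-yl)chroman-3-ol
Product: 17 (2R,3R)-5,7-bis(benzyloxy)-2-[3,4-bis(benzyloxy)phenyl]-8-bromo-6-(8-bromo-penta-O-benzylepicatechin-4β-yl)chroman-3-ol
Conditions: NBS (1.05 equiv), CH2Cl2, −78 to 0 °C
Reagents that add atoms: N-bromosuccinimide, BrN1C(=O)CCC1=O
Why: Electrophilic bromination at C8 of the upper unit, the position between the ring oxygen and one benzyloxy group at which 5,7-dialkoxyflavans are known to brominate; the other ring A is fully substituted and the catechol ether rings are less activated. This cap deactivates the last nucleophilic ring of the future electrophile.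

Step 14
Reactants: 17 (2R,3R)-5,7-bis(benzyloxy)-2-[3,4-bis(benzyloxy)phenyl]-8-bromo-6-(8-bromo-penta-O-benzylepicatechin-4β-yl)chroman-3-ol
Product: 18 (2R,3R,4S)-5,7-bis(benzyloxy)-2-[3,4-bis(benzyloxy)phenyl]-8-bromo-6-(8-bromo-penta-O-benzylepicatechin-4β-yl)-4-(2-ethoxyethoxy)chroman-3-ol
Conditions: DDQ (1.5 equiv), 2-ethoxyethanol (5 equiv), CH2Cl2, rt
Reagents that add atoms: 2-ethoxyethanol, CCOCCO
Why: The same oxidative C4 etherification as in step 2, here on the lower unit, whose pseudo-axial C4–H is aligned with the π system of its ring A. The interflavan C–H lies close to the plane of the doubly ortho-substituted ring and is pseudo-equatorial on its own ring C, so it is a poor hydride donor; the alcohol adds trans to the free 3-hydroxyl.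

Step 15
Reactants: 18 (2R,3R,4S)-5,7-bis(benzyloxy)-2-[3,4-bis(benzyloxy)phenyl]-8-bromo-6-(8-bromo-penta-O-benzylepicatechin-4β-yl)-4-(2-ethoxyethoxy)chroman-3-ol; 16 (2R,3R)-5,7-bis(benzyloxy)-2-[3,4-bis(benzyloxy)phenyl]-8-bromo-6-(penta-O-benzylepicatechin-4β-yl)chroman-3-ol
Product: 19 octadeca-O-benzyl-tribromo tetramer [epicatechin-(4β→6)-epicatechin-(4β→8)-epicatechin-(4β→6)-epicatechin carrying benzyl ethers on all sixteen phenolic oxygens plus the 3-oxygens of the first/third units counted from the top; bromine at C8 of the first/second/fourth units; free 3-hydroxyls on the second/fourth units]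
Conditions: nucleophilic dimer in 1.5-fold excess, TMSOTf (0.5 equiv), CH2Cl2, −78 to −40 °C; Et3N quench
Reagents that add atoms: none
Why: Lewis-acid-mediated Friedel–Crafts union of a 4-(2-ethoxyethoxy)flavan with a benzylated flavan nucleophile, the standard way to a 4→8 interflavan bond. The cation at C4 of unit 2 should be taken by the upper unit of 16, at C8 in preference to the more hindered C6, since every other ring A is either fully substituted or deactivated by its C8 bromine. The 2,3-cis substituents of unit 2 direct the attack to the β face and so set its C4.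

Step 16
Reactants: 19 octadeca-O-benzyl-tribromo tetramer
Product: 20 epicatechin-(4β→6)-epicatechin-(4β→8)-epicatechin-(4β→6)-epicatechin (CNP0120618.1)
Conditions: H2 (1 atm), Pd(OH)2/C, NaOAc (3.5 equiv), THF–MeOH–H2O, rt
Reagents that add atoms: none
Why: Hydrogenolysis removes the eighteen benzyl ethers and reduces the three aryl C–Br bonds in one operation, as is usual for bromine-capped, benzylated flavan oligomers. Acetate takes up the hydrogen bromide so that the acid-labile interflavan bonds are not exposed to strong acid, and unlike an amine it does not slow ether cleavage.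

## Compound list

1 | (−)-epicatechin, (2R,3R)-2-(3,4-dihydroxyphenyl)chromane-3,5,7-triol | O[C@@H]1Cc2c(O)cc(O)cc2O[C@@H]1c1ccc(O)c(O)c1 | starting material

2 | penta-O-benzylepicatechin, (2R,3R)-3,5,7-tris(benzyloxy)-2-[3,4-bis(benzyloxy)phenyl]chromane | O(Cc9ccccc9)c1cc(OCc9ccccc9)c2c(c1)O[C@H](c7ccc(OCc9ccccc9)c(OCc9ccccc9)c7)[C@H](OCc9ccccc9)C2 | intermediate

3 | (2R,3R,4S)-3,5,7-tris(benzyloxy)-2-[3,4-bis(benzyloxy)phenyl]-4-(2-ethoxyethoxy)chromane (4β ether) | O(Cc9ccccc9)c1cc(OCc9ccccc9)c2c(c1)O[C@H](c7ccc(OCc9ccccc9)c(OCc9ccccc9)c7)[C@H](OCc9ccccc9)[C@H]2OCCOCC | intermediate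

4 | phloroglucinol, benzene-1,3,5-triol | Oc1cc(O)cc(O)c1 | starting material

5 | 2-(penta-O-benzylepicatechin-4β-yl)benzene-1,3,5-triol | O(Cc9ccccc9)c1cc(OCc9ccccc9)c2c(c1)O[C@H](c7ccc(OCc9ccccc9)c(OCc9ccccc9)c7)[C@H](OCc9ccccc9)[C@H]2c1c(O)cc(O)cc1O | intermediate

6 | 2-(penta-O-benzylepicatechin-4β-yl)-5-(triisopropylsilyloxy)benzene-1,3-diol | O(Cc9ccccc9)c1cc(OCc9ccccc9)c2c(c1)O[C@H](c7ccc(OCc9ccccc9)c(OCc9ccccc9)c7)[C@H](OCc9ccccc9)[C@H]2c1c(O)cc(O[Si](C(C)C)(C(C)C)C(C)C)cc1O | intermediate

7 | [3,5-bis(benzyloxy)-4-(penta-O-benzylepicatechin-4β-yl)phenoxy]triisopropylsilane | O(Cc9ccccc9)c1cc(OCc9ccccc9)c2c(c1)O[C@H](c7ccc(OCc9ccccc9)c(OCc9ccccc9)c7)[C@H](OCc9ccccc9)[C@H]2c1c(OCc9ccccc9)cc(O[Si](C(C)C)(C(C)C)C(C)C)cc1OCc9ccccc9 | intermediate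

8 | 3,5-bis(benzyloxy)-4-(penta-O-benzylepicatechin-4β-yl)phenol | O(Cc9ccccc9)c1cc(OCc9ccccc9)c2c(c1)O[C@H](c7ccc(OCc9ccccc9)c(OCc9ccccc9)c7)[C@H](OCc9ccccc9)[C@H]2c1c(OCc9ccccc9)cc(O)cc1OCc9ccccc9 | intermediate

9 | 2-bromo-3,5-bis(benzyloxy)-4-(penta-O-benzylepicatechin-4β-yl)phenol | O(Cc9ccccc9)c1cc(OCc9ccccc9)c2c(c1)O[C@H](c7ccc(OCc9ccccc9)c(OCc9ccccc9)c7)[C@H](OCc9ccccc9)[C@H]2c1c(OCc9ccccc9)c(Br)c(O)cc1OCc9ccccc9 | intermediate

10 | 3-bromo-2-hydroxy-4,6-bis(benzyloxy)-5-(penta-O-benzylepicatechin-4β-yl)benzaldehyde | O(Cc9ccccc9)c1cc(OCc9ccccc9)c2c(c1)O[C@H](c7ccc(OCc9ccccc9)c(OCc9ccccc9)c7)[C@H](OCc9ccccc9)[C@H]2c1c(OCc9ccccc9)c(Br)c(O)c(C=O)c1OCc9ccccc9 | intermediate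

11 | 3,4-bis(benzyloxy)benzaldehyde | O=Cc1ccc(OCc2ccccc2)c(OCc2ccccc2)c1 | starting material

12 | (E)-3-[3,4-bis(benzyloxy)phenyl]prop-2-enal | O=C/C=C/c1ccc(OCc2ccccc2)c(OCc2ccccc2)c1 | intermediate

13 | (2R)-5,7-bis(benzyloxy)-2-[3,4-bis(benzyloxy)phenyl]-8-bromo-6-(penta-O-benzylepicatechin-4β-yl)-2H-chromene-3-carbaldehyde | O(Cc9ccccc9)c1cc(OCc9ccccc9)c2c(c1)O[C@H](c7ccc(OCc9ccccc9)c(OCc9ccccc9)c7)[C@H](OCc9ccccc9)[C@H]2c1c(OCc9ccccc9)c(Br)c2c(c1OCc9ccccc9)C=C(C=O)[C@@H](c7ccc(OCc9ccccc9)c(OCc9ccccc9)c7)O2 | intermediate

14 | (2R)-5,7-bis(benzyloxy)-2-[3,4-bis(benzyloxy)phenyl]-8-bromo-6-(penta-O-benzylepicatechin-4β-yl)-2H-chromen-3-yl formate | O(Cc9ccccc9)c1cc(OCc9ccccc9)c2c(c1)O[C@H](c7ccc(OCc9ccccc9)c(OCc9ccccc9)c7)[C@H](OCc9ccccc9)[C@H]2c1c(OCc9ccccc9)c(Br)c2c(c1OCc9ccccc9)C=C(OC=O)[C@@H](c7ccc(OCc9ccccc9)c(OCc9ccccc9)c7)O2 | intermediate (not isolated)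

15 | (2R)-5,7-bis(benzyloxy)-2-[3,4-bis(benzyloxy)phenyl]-8-bromo-6-(penta-O-benzylepicatechin-4β-yl)chroman-3-one | O(Cc9ccccc9)c1cc(OCc9ccccc9)c2c(c1)O[C@H](c7ccc(OCc9ccccc9)c(OCc9ccccc9)c7)[C@H](OCc9ccccc9)[C@H]2c1c(OCc9ccccc9)c(Br)c2c(c1OCc9ccccc9)CC(=O)[C@@H](c7ccc(OCc9ccccc9)c(OCc9ccccc9)c7)O2 | intermediate

16 | (2R,3R)-5,7-bis(benzyloxy)-2-[3,4-bis(benzyloxy)phenyl]-8-bromo-6-(penta-O-benzylepicatechin-4β-yl)chroman-3-ol | O(Cc9ccccc9)c1cc(OCc9ccccc9)c2c(c1)O[C@H](c7ccc(OCc9ccccc9)c(OCc9ccccc9)c7)[C@H](OCc9ccccc9)[C@H]2c1c(OCc9ccccc9)c(Br)c2c(c1OCc9ccccc9)C[C@@H](O)[C@@H](c7ccc(OCc9ccccc9)c(OCc9ccccc9)c7)O2 | intermediate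

17 | (2R,3R)-5,7-bis(benzyloxy)-2-[3,4-bis(benzyloxy)phenyl]-8-bromo-6-(8-bromo-penta-O-benzylepicatechin-4β-yl)chroman-3-ol | O(Cc9ccccc9)c1cc(OCc9ccccc9)c2c(c1Br)O[C@H](c7ccc(OCc9ccccc9)c(OCc9ccccc9)c7)[C@H](OCc9ccccc9)[C@H]2c1c(OCc9ccccc9)c(Br)c2c(c1OCc9ccccc9)C[C@@H](O)[C@@H](c7ccc(OCc9ccccc9)c(OCc9ccccc9)c7)O2 | intermediate

18 | (2R,3R,4S)-5,7-bis(benzyloxy)-2-[3,4-bis(benzyloxy)phenyl]-8-bromo-6-(8-bromo-penta-O-benzylepicatechin-4β-yl)-4-(2-ethoxyethoxy)chroman-3-ol (4β ether) | O(Cc9ccccc9)c1cc(OCc9ccccc9)c2c(c1Br)O[C@H](c7ccc(OCc9ccccc9)c(OCc9ccccc9)c7)[C@H](OCc9ccccc9)[C@H]2c1c(OCc9ccccc9)c(Br)c2c(c1OCc9ccccc9)[C@H](OCCOCC)[C@@H](O)[C@@H](c7ccc(OCc9ccccc9)c(OCc9ccccc9)c7)O2 | intermediate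

19 | octadeca-O-benzyl-tribromo epicatechin-(4β→6)-epicatechin-(4β→8)-epicatechin-(4β→6)-epicatechin (benzyl on all sixteen phenolic oxygens plus the 3-oxygens of the first/third units counted from the top; bromine at C8 of the first/second/fourth units; free 3-hydroxyls on the second/fourth units) | O(Cc9ccccc9)c1cc(OCc9ccccc9)c2c(c1Br)O[C@H](c7ccc(OCc9ccccc9)c(OCc9ccccc9)c7)[C@H](OCc9ccccc9)[C@H]2c1c(OCc9ccccc9)c(Br)c2c(c1OCc9ccccc9)[C@H](c1c(OCc9ccccc9)cc(OCc9ccccc9)c3c1O[C@H](c7ccc(OCc9ccccc9)c(OCc9ccccc9)c7)[C@H](OCc9ccccc9)[C@H]3c1c(OCc9ccccc9)c(Br)c3c(c1OCc9ccccc9)C[C@@H](O)[C@@H](c7ccc(OCc9ccccc9)c(OCc9ccccc9)c7)O3)[C@@H](O)[C@@H](c7ccc(OCc9ccccc9)c(OCc9ccccc9)c7)O2 | intermediate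

20 | epicatechin-(4β→6)-epicatechin-(4β→8)-epicatechin-(4β→6)-epicatechin, CNP0120618.1 | Oc1cc(O)c2c(c1)O[C@H](c1ccc(O)c(O)c1)[C@H](O)[C@H]2c1c(O)cc2c(c1O)[C@H](c1c(O)cc(O)c3c1O[C@H](c1ccc(O)c(O)c1)[C@H](O)[C@H]3c1c(O)cc3c(c1O)C[C@@H](O)[C@@H](c1ccc(O)c(O)c1)O3)[C@@H](O)[C@@H](c1ccc(O)c(O)c1)O2 | target

## Step count and least certain steps

Total: 16 steps. Longest linear sequence: 15 steps (steps 1 to 8 and 10 to 16). Step 9 is the one-step side branch, and 16 enters step 15 a second time as the nucleophile.

**Step 10 (key step).** The annulation may stall, because the phenol is hydrogen-bonded and flanked by bromine, the formyl group is flanked by a benzyloxy group, and the electron-rich enal gives a weakly electrophilic iminium ion. The facial selectivity may also erode through reversal of the conjugate addition before the aldol closure. The fallback brings in the C2–C3 unit as a nitroalkene and so removes both the iminium activation and the later formyl excision. From 11, a Henry condensation with nitromethane (NH4OAc, AcOH, heat) gives (E)-1,2-bis(benzyloxy)-4-(2-nitroethenyl)benzene F1. 10 and F1 then react under DABCO in an oxa-Michael–Henry–dehydration sequence to the 3-nitro-2H-chromene F2, whose two C2 epimers are diastereomers and are separated, the 2R epimer being carried on. Buffered aqueous TiCl3 (NH4OAc, THF) reduces and hydrolyses the nitroalkene to the ketone, and the route is rejoined at 15.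

**Step 4.** Site selectivity may be lost, with silylation at an ortho hydroxyl or at two hydroxyls, if the flavanyl group shields its neighbours less than expected. The fallback buys the oxygen differentiation in with the nucleophile. Commercial 3,5-bis(benzyloxy)phenol F3 is silylated (TIPSCl, imidazole) to [3,5-bis(benzyloxy)phenoxy]triisopropylsilane F4. Starting from 3, F4 is used in large excess in a TMSOTf-mediated Friedel–Crafts arylation at −78 °C, and the product arylated between the two benzyloxy groups is separated from any isomer arylated next to the silyloxy group. The route is rejoined at 7, two steps shorter but with a position-selectivity question in the arylation that the main route avoids.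

**Step 11.** The peracid may oxidise the electron-rich ether rings or epoxidise the enol formate, and the ketone may epimerise at C2 while the formate is cleaved. The fallback excises the formyl carbon as carbon dioxide without a peracid. From 13, oxidation with NaClO2 (NaH2PO4, 2-methylbut-2-ene, t-BuOH–THF–H2O) gives the 2H-chromene-3-carboxylic acid F5. A Curtius rearrangement with (PhO)2P(O)N3 and Et3N in toluene at 80 °C in the presence of 2-(trimethylsilyl)ethanol gives the 2-(trimethylsilyl)ethyl enecarbamate F6. TBAF then releases the enamine, which hydrolyses on aqueous work-up, and the route is rejoined at 15.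

**Step 15.** The acid may cleave or scramble the interflavan bonds already present, the cation may be taken at C6 instead of C8 of unit 3, or a free 3-hydroxyl may capture it. The fallback replaces acid activation by thiophilic activation under neutral conditions. From 18, exchange of the 2-ethoxyethoxy group with the aluminium thiolate made from 2-sulfanylbenzothiazole and AlMe3 gives the 4β-(benzothiazol-2-ylsulfanyl) dimer F7. AgBF4 in THF at 0 °C then ionises the C–S bond in the presence of 16, and the route is rejoined at 19.

## Further compounds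

F1 | step 10 | (E)-1,2-bis(benzyloxy)-4-(2-nitroethenyl)benzene | [O-][N+](=O)/C=C/c1ccc(OCc2ccccc2)c(OCc2ccccc2)c1
F2 | step 10 | (2R)-5,7-bis(benzyloxy)-2-[3,4-bis(benzyloxy)phenyl]-8-bromo-3-nitro-6-(penta-O-benzylepicatechin-4β-yl)-2H-chromene | O(Cc9ccccc9)c1cc(OCc9ccccc9)c2c(c1)O[C@H](c7ccc(OCc9ccccc9)c(OCc9ccccc9)c7)[C@H](OCc9ccccc9)[C@H]2c1c(OCc9ccccc9)c(Br)c2c(c1OCc9ccccc9)C=C([N+](=O)[O-])[C@@H](c7ccc(OCc9ccccc9)c(OCc9ccccc9)c7)O2
F3 | step 4 | 3,5-bis(benzyloxy)phenol | Oc1cc(OCc2ccccc2)cc(OCc2ccccc2)c1
F4 | step 4 | [3,5-bis(benzyloxy)phenoxy]triisopropylsilane | CC(C)[Si](Oc1cc(OCc2ccccc2)cc(OCc2ccccc2)c1)(C(C)C)C(C)C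
F5 | step 11 | (2R)-5,7-bis(benzyloxy)-2-[3,4-bis(benzyloxy)phenyl]-8-bromo-6-(penta-O-benzylepicatechin-4β-yl)-2H-chromene-3-carboxylic acid | O(Cc9ccccc9)c1cc(OCc9ccccc9)c2c(c1)O[C@H](c7ccc(OCc9ccccc9)c(OCc9ccccc9)c7)[C@H](OCc9ccccc9)[C@H]2c1c(OCc9ccccc9)c(Br)c2c(c1OCc9ccccc9)C=C(C(=O)O)[C@@H](c7ccc(OCc9ccccc9)c(OCc9ccccc9)c7)O2
F6 | step 11 | 2-(trimethylsilyl)ethyl N-[(2R)-5,7-bis(benzyloxy)-2-[3,4-bis(benzyloxy)phenyl]-8-bromo-6-(penta-O-benzylepicatechin-4β-yl)-2H-chromen-3-yl]carbamate | O(Cc9ccccc9)c1cc(OCc9ccccc9)c2c(c1)O[C@H](c7ccc(OCc9ccccc9)c(OCc9ccccc9)c7)[C@H](OCc9ccccc9)[C@H]2c1c(OCc9ccccc9)c(Br)c2c(c1OCc9ccccc9)C=C(NC(=O)OCC[Si](C)(C)C)[C@@H](c7ccc(OCc9ccccc9)c(OCc9ccccc9)c7)O2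
F7 | step 15 | (2R,3S,4S)-4-(benzothiazol-2-ylsulfanyl)-5,7-bis(benzyloxy)-2-[3,4-bis(benzyloxy)phenyl]-8-bromo-6-(8-bromo-penta-O-benzylepicatechin-4β-yl)chroman-3-ol (4β thioether; same spatial arrangement as 18, the descriptor at C3 changes by the sequence rule only) | O(Cc9ccccc9)c1cc(OCc9ccccc9)c2c(c1Br)O[C@H](c7ccc(OCc9ccccc9)c(OCc9ccccc9)c7)[C@H](OCc9ccccc9)[C@H]2c1c(OCc9ccccc9)c(Br)c2c(c1OCc9ccccc9)[C@H](Sc1nc3ccccc3s1)[C@@H](O)[C@@H](c7ccc(OCc9ccccc9)c(OCc9ccccc9)c7)O2
A1 | alternative 1 | benzylated unit 1–(4β→6)–unit 2 dimer carrying a free 3-OH on unit 1, 3-O-benzyl and 8-bromo on unit 2 | O(Cc9ccccc9)c1cc(OCc9ccccc9)c2c(c1)O[C@H](c7ccc(OCc9ccccc9)c(OCc9ccccc9)c7)[C@H](O)[C@H]2c1c(OCc9ccccc9)c(Br)c2c(c1OCc9ccccc9)C[C@@H](OCc9ccccc9)[C@@H](c7ccc(OCc9ccccc9)c(OCc9ccccc9)c7)O2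
A2 | alternative 1 | 3,5-bis(benzyloxy)phenyl ether of the trans-2,3-epoxy-1-[3,4-bis(benzyloxy)phenyl]propan-1-ol whose C3 carries the 8-bromo-penta-O-benzylepicatechin-6-yl group | O(Cc9ccccc9)c1cc(OCc9ccccc9)cc(c1)O[C@H](c7ccc(OCc9ccccc9)c(OCc9ccccc9)c7)[C@@H]3O[C@H]3c1c(OCc9ccccc9)c(Br)c2c(c1OCc9ccccc9)C[C@@H](OCc9ccccc9)[C@@H](c7ccc(OCc9ccccc9)c(OCc9ccccc9)c7)O2
A3 | alternative 2 | 5-(benzyloxy)-2-{(E)-3-[3,4-bis(benzyloxy)phenyl]prop-2-enyl}-4-(penta-O-benzylepicatechin-4β-yl)-3-(triisopropylsilyloxy)phenol | O(Cc9ccccc9)c1cc(OCc9ccccc9)c2c(c1)O[C@H](c7ccc(OCc9ccccc9)c(OCc9ccccc9)c7)[C@H](OCc9ccccc9)[C@H]2c1c(OCc9ccccc9)cc(O)c(C/C=C/c7ccc(OCc9ccccc9)c(OCc9ccccc9)c7)c1O[Si](C(C)C)(C(C)C)C(C)C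
A4 | alternative 2 | 3-(benzyloxy)-2-(penta-O-benzylepicatechin-4β-yl)cyclobut-2-en-1-one | O(Cc9ccccc9)c1cc(OCc9ccccc9)c2c(c1)O[C@H](c7ccc(OCc9ccccc9)c(OCc9ccccc9)c7)[C@H](OCc9ccccc9)[C@H]2C1=C(OCc9ccccc9)CC1=O
A5 | alternative 2 | {(E)-5-[3,4-bis(benzyloxy)phenyl]pent-4-en-1-ynyloxy}triisopropylsilane | CC(C)[Si](OC#CC/C=C/c1ccc(OCc2ccccc2)c(OCc2ccccc2)c1)(C(C)C)C(C)C
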